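**Retrosynthetic overview**

1. The strategy rests on ring A, the benzene ring: it is a hydroquinone whose crowded oxygen on C2 (between C1, which carries the chain, and C3, which carries OMe) is acetylated while the open oxygen on C5 is free. This pattern is built in by making the arene last, not by differentiating a hydroquinone.
2. Ring A ⇒ 4-acetoxy-4-alkenyl-3-methoxycyclobutenone 12 (4π ring opening, then 6π closure forming arene bond C5–C6). This is the only ring made, and it is made in the last step.
3. 12 ⇒ alkenyllithium from (R)-bromoalkenol 6 + methyl semisquarate 9 (bond to the ring carbon that becomes C2), with both alkoxides acetylated in the flask; 9 comes from dimethyl squarate 7.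
4. 6 ⇒ tetradecanal 3 + a 2-bromoallyl unit from 2,3-dibromopropene 1; an enantioselective allylboration sets the only stereocentre.

Key step: step 6

Assumption: the (S,S)-bis-sulfonamide boron controller is taken to deliver the 2-bromoallyl group to the si face of an unbranched aliphatic aldehyde; if the sense proves to be the opposite, the (R,R)-controller is used with no other change.

**Route**

Step 1
Reactants: 1 2,3-dibromopropene
Product: 2 tributyl(2-bromoprop-2-en-1-yl)stannane
Conditions: Bu3SnH, LiN(iPr)2, THF, 0 °C; then 1, −78 °C
Reagents that add atoms: tributyltin hydride, CCCC[SnH](CCCC)CCCC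
Why: Allylic substitution (SN2 or SN2′, which give the same product on this allyl unit) of the allylic bromide by the stannyl anion, while the vinylic C–Br bond should stay intact at −78 °C.

Step 2
Reactants: 2 tributyl(2-bromoprop-2-en-1-yl)stannane; 3 tetradecanal
Product: 6 (R)-2-bromoheptadec-1-en-4-ol, via B-(2-bromoallyl)diazaborolidine 4 (not isolated), via boron alkoxide 5 (not isolated)
Conditions: (S,S)-TsNHCH(Ph)CH(Ph)NHTs, BBr3, CH2Cl2, 0 °C to rt, then evacuate; 2, CH2Cl2, rt; 3, −78 °C; aq. pH 7 buffer
Reagents that add atoms: none
Why: Corey allylboration, in which tin-to-boron exchange on the chiral B-bromodiazaborolidine gives allylborane 4, which transfers the 2-bromoallyl group to the si face of the aldehyde through a closed chair transition state (alkyl chain equatorial), so that the C2-symmetric (S,S)-bis-sulfonamide sets the (R)-carbinol, and hydrolysis of 5 releases 6 and the recoverable controller.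

Step 3
Reactants: 7 dimethyl squarate
Product: 8 4-hydroxy-2,3-dimethoxycyclobut-2-en-1-one (racemic)
Conditions: LiAlH(OtBu)3, THF, −78 °C; aq. work-up
Reagents that add atoms: none
Why: 1,2-Reduction of one squarate carbonyl by a bulky, mild hydride donor, which should stop at the mono-alcohol because the remaining carbonyl is a deactivated vinylogous ester next to an alkoxide; the new stereocentre is racemic and is destroyed in step 4.

Step 4
Reactants: 8 4-hydroxy-2,3-dimethoxycyclobut-2-en-1-one
Product: 9 3-methoxycyclobut-3-ene-1,2-dione (methyl semisquarate)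
Conditions: conc. HCl (cat.), CH2Cl2, rt
Reagents that add atoms: water, O
Why: Acid-promoted 1,3-carbonyl transposition, in which ionisation of the allylic hydroxyl gives a methoxy-stabilised cyclobutenyl cation, water adds at the distal methoxy-bearing carbon and the hemiketal loses methanol, the standard conversion of squarate adducts into cyclobutenediones.

Step 5
Reactants: 6 (R)-2-bromoheptadec-1-en-4-ol; 9 3-methoxycyclobut-3-ene-1,2-dione
Product: 12 4-acetoxy-4-[(4R)-4-acetoxyheptadec-1-en-2-yl]-3-methoxycyclobut-2-en-1-one (epimer mixture at the ring sp3 carbon), via dilithio alkenyl alkoxide 10 (not isolated), via dilithium dialkoxide 11 (not isolated)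
Conditions: 6, t-BuLi (3.0 equiv), Et2O–THF, −78 °C; cannulated into 9, THF, −78 °C; Ac2O (5 equiv), −78 to 0 °C
Reagents that add atoms: acetic anhydride, CC(=O)OC(C)=O
Why: Deprotonation and bromine–lithium exchange give alkenyllithium 10, which should add 1,2 to the more electrophilic carbonyl of 9 (the one next to the methoxy-bearing carbon; the other is a vinylogous ester carbonyl), and both lithium alkoxides of 11 are then O-acylated by acetic anhydride, the carbinol stereocentre being untouched and the new ring carbon formed as an inconsequential epimer mixture.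

Step 6
Reactants: 12 4-acetoxy-4-[(4R)-4-acetoxyheptadec-1-en-2-yl]-3-methoxycyclobut-2-en-1-one
Product: 15 (2R)-1-(2-acetoxy-5-hydroxy-3-methoxyphenyl)pentadecan-2-yl acetate, via dienylketene 13 (not isolated), via cyclohexadienone 14 (not isolated)
Conditions: degassed p-xylene (0.01 M), 140 °C, argon
Reagents that add atoms: none
Why: Heating opens the cyclobutenone by thermal conrotatory 4π electrocyclic cleavage of its C1–C4 bond to dienylketene 13, whose ketene carbon and terminal alkene CH2 are the ends of a hexatriene; thermal disrotatory 6π electrocyclisation joins them (arene bond C5–C6) to give cyclohexa-2,4-dienone 14, which enolises to the phenol. This is the Moore-type ring expansion of 4-alkenyl-4-oxycyclobutenones to hydroquinone derivatives, run here on the 4-acetoxy compound. Ring A is closed by the 6π electrocyclisation, with all six ring atoms already assembled in 13 (four from the cyclobutenone, two from the alkene). No stereocentre is created: the ring sp3 carbon of 12 becomes aromatic C2, so both epimers converge, and the side-chain (R)-carbinol acetate is remote and untouched. The step needs the alkenyl group to turn inward on ring opening, which the stronger outward preference of the oxygen substituent on the same carbon should supply; because ring opening is reversible and 12 has no free hydroxyl to trap a ketene, a wrongly rotated ketene should reclose and be funnelled through 13. The regiochemistry is fixed by the substrate: the ketene carbonyl becomes the free C5 phenol and the already acetylated carbinol carbon becomes C2 between C1 and C3, so no phenol has to be acylated selectively.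

**Compound list**

1 | 2,3-dibromopropene | C=C(Br)CBr | starting material
2 | tributyl(2-bromoprop-2-en-1-yl)stannane | C=C(Br)C[Sn](CCCC)(CCCC)CCCC | intermediate
3 | tetradecanal | CCCCCCCCCCCCCC=O | starting material
4 | (4S,5S)-2-(2-bromoprop-2-en-1-yl)-4,5-diphenyl-1,3-bis(4-methylphenylsulfonyl)-1,3,2-diazaborolidine | C=C(Br)CB1N(S(=O)(=O)c2ccc(C)cc2)[C@@H](c2ccccc2)[C@H](c2ccccc2)N1S(=O)(=O)c1ccc(C)cc1 | intermediate (not isolated)
5 | (4S,5S)-2-{[(4R)-2-bromoheptadec-1-en-4-yl]oxy}-4,5-diphenyl-1,3-bis(4-methylphenylsulfonyl)-1,3,2-diazaborolidine | CCCCCCCCCCCCC[C@H](CC(Br)=C)OB1N(S(=O)(=O)c2ccc(C)cc2)[C@@H](c2ccccc2)[C@H](c2ccccc2)N1S(=O)(=O)c1ccc(C)cc1 | intermediate (not isolated)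
6 | (R)-2-bromoheptadec-1-en-4-ol | CCCCCCCCCCCCC[C@H](CC(Br)=C)O | intermediate
7 | dimethyl squarate (3,4-dimethoxycyclobut-3-ene-1,2-dione) | COC1=C(OC)C(=O)C1=O | starting material
8 | 4-hydroxy-2,3-dimethoxycyclobut-2-en-1-one (racemic) | COC1=C(OC)C(O)C1=O | intermediate
9 | 3-methoxycyclobut-3-ene-1,2-dione (methyl semisquarate) | COC1=CC(=O)C1=O | intermediate
10 | lithium (R)-2-lithioheptadec-1-en-4-olate | CCCCCCCCCCCCC[C@H](CC([Li])=C)O[Li] | intermediate (not isolated)
11 | dilithium dialkoxide of 4-hydroxy-4-[(4R)-4-hydroxyheptadec-1-en-2-yl]-3-methoxycyclobut-2-en-1-one | CCCCCCCCCCCCC[C@H](CC(=C)C1(O[Li])C(OC)=CC1=O)O[Li] | intermediate (not isolated)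
12 | 4-acetoxy-4-[(4R)-4-acetoxyheptadec-1-en-2-yl]-3-methoxycyclobut-2-en-1-one (epimer mixture at the ring carbon) | CCCCCCCCCCCCC[C@H](CC(=C)C1(OC(C)=O)C(OC)=CC1=O)OC(C)=O | intermediate
13 | (3Z,7R)-4,7-diacetoxy-3-methoxy-5-methylideneicosa-1,3-dien-1-one (dienylketene) | CCCCCCCCCCCCC[C@H](CC(=C)/C(OC(C)=O)=C(OC)\C=C=O)OC(C)=O | intermediate (not isolated)
14 | 4-acetoxy-5-[(2R)-2-acetoxypentadecyl]-3-methoxycyclohexa-2,4-dien-1-one | CCCCCCCCCCCCC[C@H](CC1=C(OC(C)=O)C(OC)=CC(=O)C1)OC(C)=O | intermediate (not isolated)
15 | (2R)-1-(2-acetoxy-5-hydroxy-3-methoxyphenyl)pentadecan-2-yl acetate | CCCCCCCCCCCCC[C@H](Cc1cc(O)cc(OC)c1OC(C)=O)OC(C)=O | target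

**Step count**

Total steps: 6. Longest linear sequence: 4 steps (1 → 2 → 6 → 12 → 15 through steps 1, 2, 5, 6; the squarate branch through steps 3, 4, 5, 6 is equally long).

**Steps most likely to fail, with fallbacks**

Step 5. The side-chain lithium alkoxide of 11 may attack the cyclobutenone intramolecularly before it is acylated, either by hemiketal formation at the carbonyl or by displacing methoxide at the vinylogous ester carbon. The vinyl bromide may also be dehydrobrominated instead of exchanged, or the tertiary alkoxide may be acylated incompletely. The fallback masks the carbinol so that only a mono-lithium species is used. It sets out from 6, which is silylated (TBSCl, imidazole, DMF) to tert-butyl{[(4R)-2-bromoheptadec-1-en-4-yl]oxy}dimethylsilane F1. F1 is lithiated (t-BuLi, 2 equiv, Et2O, −78 °C), added to 9, and the single alkoxide is quenched with Ac2O to give 4-acetoxy-4-[(4R)-4-(tert-butyldimethylsilyloxy)heptadec-1-en-2-yl]-3-methoxycyclobut-2-en-1-one F2. HF·pyridine in THF should remove the silyl group to give 4-acetoxy-4-[(4R)-4-hydroxyheptadec-1-en-2-yl]-3-methoxycyclobut-2-en-1-one F3. Acetylation (Ac2O, pyridine, cat. DMAP) then gives 12, where the route is rejoined.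

Step 6. Ring opening may be sluggish with the weakly donating acetoxy group. Outward rotation of the alkenyl group may divert material through acyl transfer within the wrong ketene. The product phenol may also trap the ketene intermolecularly if the solution is too concentrated. The fallback keeps the ring expansion but uses the classical free-hydroxy substrate and differentiates the two phenols afterwards by steric hindrance. It sets out from 6 (with 9): 10 is generated and added to 9 as in step 5, but 11 is quenched with aqueous NH4Cl at −78 °C to give 4-hydroxy-4-[(4R)-4-hydroxyheptadec-1-en-2-yl]-3-methoxycyclobut-2-en-1-one F4. Thermolysis in degassed p-xylene should give 2-[(2R)-2-hydroxypentadecyl]-6-methoxybenzene-1,4-diol F5. F5 is acetylated without exposure to air (Ac2O, pyridine, cat. DMAP) to (2R)-1-(2,5-diacetoxy-3-methoxyphenyl)pentadecan-2-yl acetate F6. One equivalent of pyrrolidine in CH2Cl2 at 0 °C should aminolyse the unhindered C5 aryl acetate in preference to the doubly ortho-substituted C2 aryl acetate and the alkyl acetate, giving 15.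

Step 2. Facial selectivity may be insufficient (or of the opposite sense) with the 2-bromo-substituted allylborane, and the bromoallyl metal species may be lost by β-elimination to allene during the slow tin-to-boron exchange. The fallback sets the stereocentre by resolution of an epoxide instead of by allyl transfer. It sets out from 3, which is methylenated (Me3S+ I−, KOtBu, DMSO–THF, Corey–Chaykovsky reaction) to racemic 2-tridecyloxirane F7. Hydrolytic kinetic resolution follows, using (R,R)-N,N′-bis(3,5-di-tert-butylsalicylidene)-1,2-cyclohexanediamine cobalt acetate, (salen)Co(OAc), trivalent cobalt, and 0.55 equiv of water. It should leave (R)-2-tridecyloxirane F8. Opening at the terminal carbon with LiC≡CH·H2NCH2CH2NH2 in DMSO gives (R)-heptadec-1-yn-4-ol F9. Markovnikov hydrobromination with B-bromo-9-borabicyclo[3.3.1]nonane (2.2 equiv, the first equivalent masking the hydroxyl as its borinate; CH2Cl2, 0 °C), then protonolysis with AcOH, should give 6, where the route is rejoined.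

**Further compounds**

F1 | step 5 | tert-butyl{[(4R)-2-bromoheptadec-1-en-4-yl]oxy}dimethylsilane | CCCCCCCCCCCCC[C@H](CC(Br)=C)O[Si](C)(C)C(C)(C)C
F2 | step 5 | 4-acetoxy-4-[(4R)-4-(tert-butyldimethylsilyloxy)heptadec-1-en-2-yl]-3-methoxycyclobut-2-en-1-one | CCCCCCCCCCCCC[C@H](CC(=C)C1(OC(C)=O)C(OC)=CC1=O)O[Si](C)(C)C(C)(C)C
F3 | step 5 | 4-acetoxy-4-[(4R)-4-hydroxyheptadec-1-en-2-yl]-3-methoxycyclobut-2-en-1-one | CCCCCCCCCCCCC[C@H](CC(=C)C1(OC(C)=O)C(OC)=CC1=O)O
F4 | step 6 | 4-hydroxy-4-[(4R)-4-hydroxyheptadec-1-en-2-yl]-3-methoxycyclobut-2-en-1-one | CCCCCCCCCCCCC[C@H](CC(=C)C1(O)C(OC)=CC1=O)O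
F5 | step 6 | 2-[(2R)-2-hydroxypentadecyl]-6-methoxybenzene-1,4-diol | CCCCCCCCCCCCC[C@H](Cc1cc(O)cc(OC)c1O)O
F6 | step 6 | (2R)-1-(2,5-diacetoxy-3-methoxyphenyl)pentadecan-2-yl acetate | CCCCCCCCCCCCC[C@H](Cc1cc(OC(C)=O)cc(OC)c1OC(C)=O)OC(C)=O
F7 | step 2 | 2-tridecyloxirane (racemic) | CCCCCCCCCCCCCC1CO1
F8 | step 2 | (R)-2-tridecyloxirane | CCCCCCCCCCCCC[C@@H]1CO1
F9 | step 2 | (R)-heptadec-1-yn-4-ol | CCCCCCCCCCCCC[C@H](CC#C)O
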